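Slowness is the first suspicion about a reading at 40 min, since a flask still moving would need a rate and not an end state. But the spring run fell from 21.1% to 5.9% of its starting material between 6.00 min and 12.0 min, a late rate of 0.212 /min, and 40 min holds 12.2 half-lives at that rate. So the two chemists below treat the flasks as finished and argue about the end ratio.

| setting | spring | Thursday's | Saturday's | Monday's | Sunday's | Friday's | Wednesday's |
|---|---|---|---|---|---|---|---|
| starting material | 0.76 M | 1.0 M | 0.15 M | 0.69 M | 0.25 M | 0.50 M | 2.0 M |
| remark | run made earlier |  |  |  |  |  |  |
| time |  | 40 min | 40 min | 40 min | 40 min | 40 min | 40 min |

spring run (percent of the starting material charged)

| time / min | target / % | side product / % | starting material / % |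
|---|---|---|---|
| 2.00 | 9.5 | 1.6 | 56.0 |
| 6.00 | 18.7 | 4.6 | 21.1 |
| 12.0 | 23.2 | 6.0 | 5.9 |
| 15.0 | 23.7 | 6.1 | 3.5 |
| 25.0 | 25.0 | 6.8 | 0.1 |

(standard deviation of a reading: 0.3 percentage points)

1. the flasks by share of target in all that became target or side product, highest first, at 40 min (Thursday's / Saturday's / Monday's / Sunday's / Friday's / Wednesday's)
2. the share of target in all that became target or side product of the flask you put first, at 40 min
3. the share of target in all that became target or side product of the flask you put last, at 40 min

- percentages count the starting material that a species holds: one side product or homo dimer counts as two
- the numbers in the tables scatter by 0.3 percentage points (one standard deviation)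
- steps thought possible: starting material -> intermediate A; intermediate A <-> intermediate B; starting material + intermediate A -> side product; starting material -> target; 2 starting material -> homo dimer

The first chemist, whose reckoning this is, argues from the steps. Target is made at a rate that goes as [starting material], side product at one that goes as [starting material][intermediate A], and [intermediate A] should grow with the charge. Side product per target should therefore rise in proportion to the charge. The last spring reading gives 0.358 /M; this is the ratio per molar, side product over target divided by the charge, a selectivity factor. The share is then one over one plus this ratio times the charge, which gives 94.9% for Saturday's and 58.3% for Wednesday's.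

The second chemist, who made the forecast, objects. By the forecast's reading, spring's starting material decays at about 0.29 per minute early but about 0.20 per minute late, so a second-order loss exists, and “That loss is mainly homo dimer”. Scaling from spring, the forecast lets side product go roughly as the charge times the 1.7 power of the time integral of [starting material]. The forecast reads Saturday's > Sunday's > Friday's > Monday's > Thursday's > Wednesday's, with 94% and 63%.

The flasks give Saturday's > Sunday's > Friday's > Monday's > Thursday's > Wednesday's, with 93.7% and 66.8%. Wednesday's stands 3.8 percentage points above the forecast and 8.5 points above the first chemist's figure.

    starting material → intermediate A (k = 0.120 /min)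
    intermediate A ⇌ intermediate B (K = 2.20, k = 0.160 /min)
    starting material + intermediate A → side product (k = 0.0780 /M/min)
    starting material → target (k = 0.0640 /min)
    2 starting material → homo dimer (k = 0.0920 /M/min)

Near the spring charge the first chemist's view comes close: the ratio per molar gives 80.2% for Monday's against 80.2%, and 73.6% for Thursday's against 75.7%. Wednesday's own ratio per molar is 0.249 /M, below spring's 0.358 /M. For the neighbour of Saturday's, charged 0.037 M with the time held, the ratio per molar gives 98.7%. That flask gives 98.3%, with target 34.0% and side product 0.603%.

The numbers in the tables were computed with made-up constants.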